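## Retrosynthetic overview

1. Ring C is closed last, at C2–C3. C2 is the benzylic carbon of ring B para to the free C4'–OH and also carries O1, so it can become the exocyclic carbon of a ring-B p-quinone methide; C3 is α to the C4 ketone and carries the hydroxyl, so it is the nucleophilic carbon of an enediol. Dehydrogenation of the achiral ether 11 and a catalyst-controlled intramolecular 1,6-addition give ring C, C2 and C3 in one operation.
2. 11 comes from 10 by desilylation; the C3 oxygen is put on the acetyl group of 9 by enolate hydroxylation.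
3. The prenyl group of 9 is placed between the hydroxyl that becomes C5–OH and the methoxy that becomes C7–OMe by an aromatic Claisen rearrangement of a 1,1-dimethylallyl ether (7 → 8 → 9).
4. The O1–C2 ether is made first, by Mitsunobu mono-etherification of the symmetric ketone 4 with the silyl-protected vanillyl alcohol 3 (from vanillin 1).
5. Rings A and B are bought as aromatic rings; ring C is the only ring formed.

Key step: step 8

Assumption: the sense of induction of the phosphoric acid in step 8 cannot be fixed in advance; the TRIP enantiomer that favours the (2R,3R) series is chosen by trial. Compounds 4 and 6 and the oxaziridine of step 6 are taken as commercial.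

## Route

Step 1
Reactants: 1 vanillin (4-hydroxy-3-methoxybenzaldehyde)
Product: 2 3-methoxy-4-(triisopropylsilyloxy)benzaldehyde
Conditions: TIPSCl, imidazole, DMF, rt
Reagents that add atoms: triisopropylsilyl chloride, CC(C)[Si](Cl)(C(C)C)C(C)C
Why: Standard silylation of a phenol; the bulky aryl triisopropylsilyl ether should withstand borohydride, DBU and amide bases and is removed later by fluoride.

Step 2
Reactants: 2 3-methoxy-4-(triisopropylsilyloxy)benzaldehyde
Product: 3 [3-methoxy-4-(triisopropylsilyloxy)phenyl]methanol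
Conditions: NaBH4, MeOH, 0 °C
Reagents that add atoms: none
Why: Borohydride reduction of the aryl aldehyde to the benzylic alcohol should leave the aryl silyl ether untouched.

Step 3
Reactants: 3 [3-methoxy-4-(triisopropylsilyloxy)phenyl]methanol; 4 1-(2,6-dihydroxy-4-methoxyphenyl)ethanone (slight excess)
Product: 5 1-[2-hydroxy-4-methoxy-6-{[3-methoxy-4-(triisopropylsilyloxy)phenyl]methoxy}phenyl]ethanone
Conditions: PPh3, DIAD, THF, 0 °C to rt
Reagents that add atoms: none
Why: Mitsunobu etherification of an acidic ortho-acyl phenol with a primary benzylic alcohol; 4 is symmetric, so only one mono-ether is possible, and the remaining hydroxyl is held in a hydrogen bond to the carbonyl, which should stop the reaction at mono-alkylation.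

Step 4
Reactants: 5 1-[2-hydroxy-4-methoxy-6-{[3-methoxy-4-(triisopropylsilyloxy)phenyl]methoxy}phenyl]ethanone; 6 3-chloro-3-methylbut-1-yne
Product: 7 1-[4-methoxy-2-{[3-methoxy-4-(triisopropylsilyloxy)phenyl]methoxy}-6-(2-methylbut-3-yn-2-yloxy)phenyl]ethanone
Conditions: DBU, CuCl2 (cat.), MeCN, 0 °C
Reagents that add atoms: none
Why: Copper-catalysed O-alkylation of a phenoxide with a tertiary propargylic chloride is the standard entry to 1,1-dimethylpropargyl aryl ethers and has been used on hydrogen-bonded hydroxyls ortho to a carbonyl in flavonoid work.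

Step 5
Reactants: 7 1-[4-methoxy-2-{[3-methoxy-4-(triisopropylsilyloxy)phenyl]methoxy}-6-(2-methylbut-3-yn-2-yloxy)phenyl]ethanone
Product: 9 1-[2-hydroxy-4-methoxy-6-{[3-methoxy-4-(triisopropylsilyloxy)phenyl]methoxy}-3-(3-methylbut-2-en-1-yl)phenyl]ethanone, via 1,1-dimethylallyl ether 8 (not isolated)
Conditions: H2 (1 atm), Pd/CaCO3 poisoned with Pb(OAc)2 (Lindlar catalyst), quinoline, toluene, rt; filtration; then 110 °C
Reagents that add atoms: none
Why: Semi-hydrogenation of the terminal alkyne followed by aromatic Claisen rearrangement ([3,3]) of the 1,1-dimethylallyl aryl ether should deliver the 3-methylbut-2-enyl group to the only free ortho carbon, the one between the ether oxygen and the methoxy-bearing carbon, and re-form the hydrogen-bonded phenol.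

Step 6
Reactants: 9 1-[2-hydroxy-4-methoxy-6-{[3-methoxy-4-(triisopropylsilyloxy)phenyl]methoxy}-3-(3-methylbut-2-en-1-yl)phenyl]ethanone
Product: 10 2-hydroxy-1-[2-hydroxy-4-methoxy-6-{[3-methoxy-4-(triisopropylsilyloxy)phenyl]methoxy}-3-(3-methylbut-2-en-1-yl)phenyl]ethanone
Conditions: KHMDS (2.3 equiv), THF, −78 °C; 2-(phenylsulfonyl)-3-phenyloxaziridine; AcOH quench
Reagents that add atoms: 2-(phenylsulfonyl)-3-phenyloxaziridine, O=S(=O)(c1ccccc1)N1OC1c1ccccc1
Why: Enolate hydroxylation with an N-sulfonyloxaziridine: the first equivalent of base takes the phenol, the second forms the only possible enolate, and the neutral oxidant should leave the prenyl alkene and the benzylic ether alone.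

Step 7
Reactants: 10 2-hydroxy-1-[2-hydroxy-4-methoxy-6-{[3-methoxy-4-(triisopropylsilyloxy)phenyl]methoxy}-3-(3-methylbut-2-en-1-yl)phenyl]ethanone
Product: 11 2-hydroxy-1-[2-hydroxy-6-[(4-hydroxy-3-methoxyphenyl)methoxy]-4-methoxy-3-(3-methylbut-2-en-1-yl)phenyl]ethanone
Conditions: TBAF, AcOH (1:1), THF, 0 °C
Reagents that add atoms: none
Why: Fluoride cleavage of the aryl silyl ether; the acetic acid buffer keeps the medium non-basic so that the free p-hydroxybenzyl aryl ether should not fragment by 1,6-elimination, and 11 is taken on at once.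

Step 8
Reactants: 11 2-hydroxy-1-[2-hydroxy-6-[(4-hydroxy-3-methoxyphenyl)methoxy]-4-methoxy-3-(3-methylbut-2-en-1-yl)phenyl]ethanone
Product: 13 (2R,3R)-3,5-dihydroxy-2-(4-hydroxy-3-methoxyphenyl)-7-methoxy-6-(3-methylbut-2-en-1-yl)-2,3-dihydro-4H-chromen-4-one, via quinone methide 12 (not isolated)
Conditions: DDQ (1.0 equiv), 4 Å molecular sieves, CH2Cl2, −30 °C; cold filtration from DDQH2; then TRIP (10 mol%; enantiomer chosen for 2R,3R), toluene/CH2Cl2, −30 °C, high dilution
Reagents that add atoms: none
Why: Proposed new method: DDQ should abstract hydride from the O–CH2 carbon of the free 4-hydroxy-3-methoxybenzyl ether (the known first event when DDQ oxidises p-hydroxybenzyl ethers) to give the O-aryl p-quinone methide 12, whose exocyclic carbon is the future C2; the chiral phosphoric acid then protonates the quinone methide oxygen, binds the (Z)-enediol of the hydroxyacetyl ketone, and the enediol carbon (future C3) adds to the exocyclic carbon, which rearomatises ring B and closes ring C. The closest known reaction types are phosphoric-acid-catalysed enantioselective 1,6-additions of enolisable carbonyl compounds to p-quinone methides generated in situ, and the acid-catalysed intramolecular Mannich closure of 2-aminoacetophenone imines to 2-aryl-2,3-dihydroquinolin-4-ones, the nitrogen counterpart of this ring. Ring C closes in a 6-(enolendo)-exo-trig mode with respect to the quinone methide C=C (6-endo-trig if the protonated form is drawn as the O1=C2 oxocarbenium ion). C2 is controlled by the catalyst, which holds the cation through the ring-B oxygen and the enediol through its hydroxyls and shields one face of C2; C3 follows from C2 by substrate control, because a half-chair transition state with the aryl group pseudo-equatorial and the (Z)-enediol (C3–OH cis to C4–OH, hydrogen cis to ring A) places both substituents equatorial, the 2,3-trans arrangement that is also the more stable one. The step needs C-attack over O-attack, catalysed over uncatalysed closure, and oxidation of ring B only: O-attack by the primary hydroxyl or the enol oxygen gives O,O-acetals that should re-ionise under the acid while the C–C bond is irreversible, removal of DDQH2 before the acid is added and the low temperature should keep the background reaction small, and the guaiacol unit of ring B is far more easily oxidised than the acyl-deactivated, hydrogen-bonded 5-hydroxy-6-prenyl ring A, so one equivalent of DDQ at −30 °C should not form a chromene.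

## Compound list

1 | vanillin (4-hydroxy-3-methoxybenzaldehyde) | COc1cc(C=O)ccc1O | starting material
2 | 3-methoxy-4-(triisopropylsilyloxy)benzaldehyde | COc1cc(C=O)ccc1O[Si](C(C)C)(C(C)C)C(C)C | intermediate
3 | [3-methoxy-4-(triisopropylsilyloxy)phenyl]methanol | COc1cc(CO)ccc1O[Si](C(C)C)(C(C)C)C(C)C | intermediate
4 | 1-(2,6-dihydroxy-4-methoxyphenyl)ethanone | CC(=O)c1c(O)cc(OC)cc1O | starting material
5 | 1-[2-hydroxy-4-methoxy-6-{[3-methoxy-4-(triisopropylsilyloxy)phenyl]methoxy}phenyl]ethanone | CC(=O)c1c(O)cc(OC)cc1OCc1ccc(O[Si](C(C)C)(C(C)C)C(C)C)c(OC)c1 | intermediate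
6 | 3-chloro-3-methylbut-1-yne | CC(C)(Cl)C#C | starting material
7 | 1-[4-methoxy-2-{[3-methoxy-4-(triisopropylsilyloxy)phenyl]methoxy}-6-(2-methylbut-3-yn-2-yloxy)phenyl]ethanone | CC(=O)c1c(OC(C)(C)C#C)cc(OC)cc1OCc1ccc(O[Si](C(C)C)(C(C)C)C(C)C)c(OC)c1 | intermediate
8 | 1-[4-methoxy-2-{[3-methoxy-4-(triisopropylsilyloxy)phenyl]methoxy}-6-(2-methylbut-3-en-2-yloxy)phenyl]ethanone (1,1-dimethylallyl ether) | CC(=O)c1c(OC(C)(C)C=C)cc(OC)cc1OCc1ccc(O[Si](C(C)C)(C(C)C)C(C)C)c(OC)c1 | intermediate (not isolated)
9 | 1-[2-hydroxy-4-methoxy-6-{[3-methoxy-4-(triisopropylsilyloxy)phenyl]methoxy}-3-(3-methylbut-2-en-1-yl)phenyl]ethanone | CC(=O)c1c(O)c(CC=C(C)C)c(OC)cc1OCc1ccc(O[Si](C(C)C)(C(C)C)C(C)C)c(OC)c1 | intermediate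
10 | 2-hydroxy-1-[2-hydroxy-4-methoxy-6-{[3-methoxy-4-(triisopropylsilyloxy)phenyl]methoxy}-3-(3-methylbut-2-en-1-yl)phenyl]ethanone | O=C(CO)c1c(O)c(CC=C(C)C)c(OC)cc1OCc1ccc(O[Si](C(C)C)(C(C)C)C(C)C)c(OC)c1 | intermediate
11 | 2-hydroxy-1-[2-hydroxy-6-[(4-hydroxy-3-methoxyphenyl)methoxy]-4-methoxy-3-(3-methylbut-2-en-1-yl)phenyl]ethanone | O=C(CO)c1c(O)c(CC=C(C)C)c(OC)cc1OCc1ccc(O)c(OC)c1 | intermediate
12 | 4-{[3-hydroxy-2-(hydroxyacetyl)-5-methoxy-4-(3-methylbut-2-en-1-yl)phenoxy]methylidene}-2-methoxycyclohexa-2,5-dien-1-one (quinone methide, alkene geometry not defined) | COC1=CC(=COc2cc(OC)c(CC=C(C)C)c(O)c2C(=O)CO)C=CC1=O | intermediate (not isolated)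
13 | (2R,3R)-3,5-dihydroxy-2-(4-hydroxy-3-methoxyphenyl)-7-methoxy-6-(3-methylbut-2-en-1-yl)-2,3-dihydro-4H-chromen-4-one | COc1cc([C@H]2Oc3cc(OC)c(CC=C(C)C)c(O)c3C(=O)[C@@H]2O)ccc1O | target

## Step count and risks

Total steps: 8. Longest linear sequence: 8 steps (1 → 13); 4 and 6 enter as bought compounds.

Steps most likely to fail:

Step 8 (carries the label "Proposed new method:"). The ring closure may run in part without the catalyst, promoted by acid left from the spent oxidant, which would lower the enantiomeric purity. The quinone methide may be hydrolysed by traces of water. The product may lose its configuration at C2 by reversible opening of the O1–C2 bond through a ring-B quinone methide if the mixture warms. The fallback uses known chemistry, closes the same bond, sets out from 9 and comes back at 13. The hydrogen-bonded phenol of 9 would be silylated (TBSOTf, 2,6-lutidine, CH2Cl2) to give 1-[2-(tert-butyldimethylsilyloxy)-4-methoxy-6-{[3-methoxy-4-(triisopropylsilyloxy)phenyl]methoxy}-3-(3-methylbut-2-en-1-yl)phenyl]ethanone F1. Detrifluoroacetylative diazo transfer (LiHMDS, 2,2,2-trifluoroethyl trifluoroacetate, THF, −78 °C; then MsN3, Et3N, H2O, MeCN) would pass through the trifluoroacetyl diketone F2, not isolated, to the diazoketone F3. A chiral dirhodium carboxylate such as Rh2(PTTL)4, in the antipode that leads to the 2S product, would then insert the carbenoid into the O–CH2 bond, the known chromanone-forming C–H insertion of 2-alkoxyphenyl diazoketones, to give the (2S)-flavanone F4. Hydroxylation of its potassium enolate at −78 °C with 2-(phenylsulfonyl)-3-phenyloxaziridine, anti to the 2-aryl group, would give the protected trans-dihydroflavonol F5, and HF·pyridine in THF would remove both silyl groups to give 13.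

Step 6. Double deprotonation may be incomplete, the electron-rich phenoxide ring may be attacked by the oxidant, and the enolate may add to the sulfonimine that the oxidant leaves behind. The fallback sets out from 8, which is isolated by stopping step 5 after the hydrogenation, and comes back at 10. Kinetic enolisation and silylation (LDA, TMSCl, THF, −78 °C) would give the trimethylsilyl enol ether F6. Rubottom oxidation (mCPBA, NaHCO3, CH2Cl2, −20 °C; citric acid, MeOH), in which the electron-rich enol ether should react well before the monosubstituted vinyl group and no phenoxide or prenyl alkene is present, would give the α-hydroxy ketone F7. Heating F7 in toluene at 110 °C would bring about the Claisen rearrangement and give 10.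

Step 4. Alkylation of the hydrogen-bonded ortho-acyl phenol by the tertiary electrophile may stall, or elimination of the chloride to the enyne may outrun it. The fallback sets out from 4 and comes back at 9. Direct C-prenylation of the symmetric ketone 4 (prenyl bromide, DBU, THF, rt), which can give only one mono-C-prenyl isomer, would give 1-[2,6-dihydroxy-4-methoxy-3-(3-methylbut-2-en-1-yl)phenyl]ethanone F8. Mitsunobu etherification of F8 with 3 (PPh3, DIAD, THF) would then be directed by hindrance to the hydroxyl remote from the prenyl group and give 9; the regiochemistry of this etherification would have to be proven.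

## Further compounds

F1 | step 8 | 1-[2-(tert-butyldimethylsilyloxy)-4-methoxy-6-{[3-methoxy-4-(triisopropylsilyloxy)phenyl]methoxy}-3-(3-methylbut-2-en-1-yl)phenyl]ethanone | CC(=O)c1c(O[Si](C)(C)C(C)(C)C)c(CC=C(C)C)c(OC)cc1OCc1ccc(O[Si](C(C)C)(C(C)C)C(C)C)c(OC)c1
F2 | step 8 | 1-[2-(tert-butyldimethylsilyloxy)-4-methoxy-6-{[3-methoxy-4-(triisopropylsilyloxy)phenyl]methoxy}-3-(3-methylbut-2-en-1-yl)phenyl]-4,4,4-trifluorobutane-1,3-dione (not isolated) | O=C(CC(=O)C(F)(F)F)c1c(O[Si](C)(C)C(C)(C)C)c(CC=C(C)C)c(OC)cc1OCc1ccc(O[Si](C(C)C)(C(C)C)C(C)C)c(OC)c1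
F3 | step 8 | 2-diazo-1-[2-(tert-butyldimethylsilyloxy)-4-methoxy-6-{[3-methoxy-4-(triisopropylsilyloxy)phenyl]methoxy}-3-(3-methylbut-2-en-1-yl)phenyl]ethanone | [N-]=[N+]=CC(=O)c1c(O[Si](C)(C)C(C)(C)C)c(CC=C(C)C)c(OC)cc1OCc1ccc(O[Si](C(C)C)(C(C)C)C(C)C)c(OC)c1
F4 | step 8 | (2S)-5-(tert-butyldimethylsilyloxy)-7-methoxy-2-[3-methoxy-4-(triisopropylsilyloxy)phenyl]-6-(3-methylbut-2-en-1-yl)-2,3-dihydro-4H-chromen-4-one | COc1cc([C@H]2Oc3cc(OC)c(CC=C(C)C)c(O[Si](C)(C)C(C)(C)C)c3C(=O)C2)ccc1O[Si](C(C)C)(C(C)C)C(C)C
F5 | step 8 | (2R,3R)-5-(tert-butyldimethylsilyloxy)-3-hydroxy-7-methoxy-2-[3-methoxy-4-(triisopropylsilyloxy)phenyl]-6-(3-methylbut-2-en-1-yl)-2,3-dihydro-4H-chromen-4-one | COc1cc([C@H]2Oc3cc(OC)c(CC=C(C)C)c(O[Si](C)(C)C(C)(C)C)c3C(=O)[C@@H]2O)ccc1O[Si](C(C)C)(C(C)C)C(C)C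
F6 | step 6 | triisopropyl{2-methoxy-4-[(5-methoxy-3-(2-methylbut-3-en-2-yloxy)-2-{1-[(trimethylsilyl)oxy]ethenyl}phenoxy)methyl]phenoxy}silane (trimethylsilyl enol ether of 8) | C=C(O[Si](C)(C)C)c1c(OC(C)(C)C=C)cc(OC)cc1OCc1ccc(O[Si](C(C)C)(C(C)C)C(C)C)c(OC)c1
F7 | step 6 | 2-hydroxy-1-[4-methoxy-2-{[3-methoxy-4-(triisopropylsilyloxy)phenyl]methoxy}-6-(2-methylbut-3-en-2-yloxy)phenyl]ethanone | O=C(CO)c1c(OC(C)(C)C=C)cc(OC)cc1OCc1ccc(O[Si](C(C)C)(C(C)C)C(C)C)c(OC)c1
F8 | step 4 | 1-[2,6-dihydroxy-4-methoxy-3-(3-methylbut-2-en-1-yl)phenyl]ethanone | CC(=O)c1c(O)cc(OC)c(CC=C(C)C)c1O
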